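**Retrosynthetic overview**
1. Butenolide (tetronic acid) ring, closed last: the O1–C2 lactone bond comes from fluoride-triggered lactonisation of a γ-silyloxy β-keto ester; the C3–C4 bond comes from a crossed Claisen condensation between the lithium enolate of methyl propionate and an (R)-α-silyloxy methyl ester (the key fragment union).
2. C5 stereocentre: Evans oxazolidinone enolate hydroxylation with the Davis oxaziridine on the C22 acyl imide, using the (R)-4-benzyl auxiliary.
3. C22 acid: malonic ester alkylation with the C20 allylic bromide, then saponification and decarboxylation.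
4. C20 chain: E-selective SeO2 oxidation of the terminal methyl of (E,E)-farnesyl acetate, and Li2CuCl4-catalysed coupling of the C1 allylic chloride with furan-3-ylmethylmagnesium chloride.
5. Ring order: the furan ring is bought intact (furan-3-ylmethanol); the butenolide ring is the only ring made, in the final step.

Assumption: the target is the drawn 4-hydroxy enol tautomer, (5R), all three chain alkenes E; the β-keto ester of the penultimate step is carried as a mixture of epimers at its methyl-bearing carbon, which becomes sp2 in the target.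

**Route**

Step 1
Reactants: 1 (2E,6E)-farnesol
Product: 2 (2E,6E)-farnesyl acetate
Conditions: Ac2O, pyridine, DMAP (cat.), CH2Cl2, 0 °C to rt
Reagents that add atoms: acetic anhydride, CC(=O)OC(C)=O
Why: DMAP-catalysed acetylation (nucleophilic acyl substitution) masks C1–OH and deactivates the C2=C3 alkene toward the following allylic oxidation.

Step 2
Reactants: 2 (2E,6E)-farnesyl acetate
Product: 3 (2E,6E,10E)-12-hydroxy-3,7,11-trimethyldodeca-2,6,10-trien-1-yl acetate
Conditions: SeO2 (0.1 equiv), salicylic acid (0.1 equiv), tBuOOH (70% aq, 3.5 equiv), CH2Cl2, 0 °C to rt; chromatography, unreacted 2 recycled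
Reagents that add atoms: tert-butyl hydroperoxide, CC(C)(C)OO (terminal oxygen source; selenium dioxide, O=[Se]=O, is the catalytic oxygen carrier)
Why: Riley allylic oxidation (ene reaction then [2,3]-sigmatropic shift) hydroxylates the (E)-methyl of the most electron-rich, least hindered terminal alkene, which fixes the 10E geometry.

Step 3
Reactants: 3 (2E,6E,10E)-12-hydroxy-3,7,11-trimethyldodeca-2,6,10-trien-1-yl acetate
Product: 4 (2E,6E,10E)-12-[(tert-butyldimethylsilyl)oxy]-3,7,11-trimethyldodeca-2,6,10-trien-1-yl acetate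
Conditions: TBSCl, imidazole, DMF, 0 °C to rt
Reagents that add atoms: tert-butyldimethylsilyl chloride, CC(C)(C)[Si](C)(C)Cl
Why: Imidazole-promoted silylation of the primary allylic alcohol gives a silyl ether that survives methanolysis, chlorination and the Grignard coupling.

Step 4
Reactants: 4 (2E,6E,10E)-12-[(tert-butyldimethylsilyl)oxy]-3,7,11-trimethyldodeca-2,6,10-trien-1-yl acetate
Product: 5 (2E,6E,10E)-12-[(tert-butyldimethylsilyl)oxy]-3,7,11-trimethyldodeca-2,6,10-trien-1-ol
Conditions: K2CO3 (0.5 equiv), MeOH, rt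
Reagents that add atoms: none
Why: Base-catalysed transesterification (Zemplén-type methanolysis) removes the acetate while the TBS ether is inert to K2CO3/MeOH.

Step 5
Reactants: 5 (2E,6E,10E)-12-[(tert-butyldimethylsilyl)oxy]-3,7,11-trimethyldodeca-2,6,10-trien-1-ol
Product: 7 tert-butyl{[(2E,6E,10E)-12-chloro-2,6,10-trimethyldodeca-2,6,10-trien-1-yl]oxy}dimethylsilane, via allylic mesylate 6 (not isolated)
Conditions: MsCl, 2,4,6-collidine, LiCl, DMF, 0 °C
Reagents that add atoms: methanesulfonyl chloride, CS(=O)(=O)Cl (its atoms are in 6 only); lithium chloride, [Li+].[Cl-] (chlorine of 7)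
Why: Collington–Meyers chlorination (in situ mesylate displaced by chloride in an SN2 step) gives the primary allylic chloride without allylic transposition or E/Z loss.

Step 6
Reactants: 8 furan-3-ylmethanol
Product: 9 3-(chloromethyl)furan
Conditions: SOCl2, pyridine, Et2O, 0 °C; used at once as a dried solution
Reagents that add atoms: thionyl chloride, O=S(Cl)Cl
Why: Chlorodehydroxylation through the chlorosulfite with pyridine as acid scavenger keeps the acid-sensitive furan intact.

Step 7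
Reactants: 9 3-(chloromethyl)furan
Product: 10 (furan-3-ylmethyl)magnesium chloride (titrated THF solution)
Conditions: Mg turnings (activated), THF, 0 °C to rt
Reagents that add atoms: magnesium, [Mg]
Why: Grignard formation by oxidative insertion of magnesium into the reactive furylmethyl C–Cl bond, kept cold and dilute to limit Wurtz dimerisation.

Step 8
Reactants: 7 tert-butyl{[(2E,6E,10E)-12-chloro-2,6,10-trimethyldodeca-2,6,10-trien-1-yl]oxy}dimethylsilane; 10 (furan-3-ylmethyl)magnesium chloride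
Product: 11 tert-butyl{[(2E,6E,10E)-13-(furan-3-yl)-2,6,10-trimethyltrideca-2,6,10-trien-1-yl]oxy}dimethylsilane
Conditions: 10 (2 equiv), Li2CuCl4 (5 mol%), THF, 0 °C
Reagents that add atoms: none
Why: Kochi-type Li2CuCl4-catalysed Grignard cross-coupling with a primary allylic chloride proceeds by direct (alpha) substitution, so the 2E alkene geometry and position are kept.

Step 9
Reactants: 11 tert-butyl{[(2E,6E,10E)-13-(furan-3-yl)-2,6,10-trimethyltrideca-2,6,10-trien-1-yl]oxy}dimethylsilane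
Product: 12 (2E,6E,10E)-13-(furan-3-yl)-2,6,10-trimethyltrideca-2,6,10-trien-1-ol
Conditions: Bu4NF (1.5 equiv), AcOH (1.5 equiv), THF, rt
Reagents that add atoms: none
Why: Fluoride-mediated desilylation driven by the strong Si–F bond, buffered with acetic acid, leaves furan and trisubstituted alkenes untouched.

Step 10
Reactants: 12 (2E,6E,10E)-13-(furan-3-yl)-2,6,10-trimethyltrideca-2,6,10-trien-1-ol
Product: 13 3-[(3E,7E,11E)-13-bromo-4,8,12-trimethyltrideca-3,7,11-trien-1-yl]furan
Conditions: CBr4, PPh3, CH2Cl2, −20 to 0 °C; filtered through silica and used at once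
Reagents that add atoms: carbon tetrabromide, BrC(Br)(Br)Br
Why: The Appel reaction converts the primary allylic alcohol to the bromide under neutral conditions by SN2 displacement of an alkoxyphosphonium ion, without transposition.

Step 11
Reactants: 13 3-[(3E,7E,11E)-13-bromo-4,8,12-trimethyltrideca-3,7,11-trien-1-yl]furan; 14 diethyl malonate
Product: 16 diethyl 2-[(2E,6E,10E)-13-(furan-3-yl)-2,6,10-trimethyltrideca-2,6,10-trien-1-yl]malonate, via sodium diethyl malonate 15 (not isolated)
Conditions: 14 (3 equiv), NaH (2.8 equiv), THF, 0 °C; then 13, 0 °C to rt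
Reagents that add atoms: sodium hydride, [Na+].[H-] (sodium is in 15 only)
Why: Malonic ester alkylation, an SN2 reaction of a soft stabilised enolate at the primary allylic bromide, with excess malonate suppressing dialkylation.

Step 12
Reactants: 16 diethyl 2-[(2E,6E,10E)-13-(furan-3-yl)-2,6,10-trimethyltrideca-2,6,10-trien-1-yl]malonate
Product: 17 2-[(2E,6E,10E)-13-(furan-3-yl)-2,6,10-trimethyltrideca-2,6,10-trien-1-yl]malonic acid
Conditions: KOH (6 equiv), EtOH/H2O 4:1, 70 °C; then cold 1 M HCl to pH 2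
Reagents that add atoms: potassium hydroxide, [K+].[OH-] (one oxygen of each CO2H)
Why: Saponification (BAc2 ester hydrolysis) of both esters; furan and isolated alkenes tolerate hot base and a brief cold dilute-acid work-up.

Step 13
Reactants: 17 2-[(2E,6E,10E)-13-(furan-3-yl)-2,6,10-trimethyltrideca-2,6,10-trien-1-yl]malonic acid
Product: 18 (4E,8E,12E)-15-(furan-3-yl)-4,8,12-trimethylpentadeca-4,8,12-trienoic acid
Conditions: pyridine, 110 °C, until CO2 evolution stops
Reagents that add atoms: none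
Why: Thermal decarboxylation of a malonic acid through a six-membered cyclic transition state under weakly basic conditions that protect furan and polyene.

Step 14
Reactants: 18 (4E,8E,12E)-15-(furan-3-yl)-4,8,12-trimethylpentadeca-4,8,12-trienoic acid; 19 (R)-4-benzyl-1,3-oxazolidin-2-one
Product: 21 (4R)-4-benzyl-3-[(4E,8E,12E)-15-(furan-3-yl)-4,8,12-trimethylpentadeca-4,8,12-trienoyl]-1,3-oxazolidin-2-one, via mixed pivalic anhydride 20 (not isolated)
Conditions: PivCl, Et3N, THF, −20 °C; then LiCl, 19, −20 °C to rt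
Reagents that add atoms: pivaloyl chloride, CC(C)(C)C(Cl)=O (its atoms are in 20 only)
Why: Mixed-anhydride N-acylation of the oxazolidinone (LiCl/Et3N activation) occurs at the unhindered acyl carbon of the pivalic mixed anhydride.

Step 15
Reactants: 21 (4R)-4-benzyl-3-[(4E,8E,12E)-15-(furan-3-yl)-4,8,12-trimethylpentadeca-4,8,12-trienoyl]-1,3-oxazolidin-2-one
Product: 23 (4R)-4-benzyl-3-[(2R,4E,8E,12E)-15-(furan-3-yl)-2-hydroxy-4,8,12-trimethylpentadeca-4,8,12-trienoyl]-1,3-oxazolidin-2-one, via sodium Z-enolate 22 (not isolated)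
Conditions: NaN(SiMe3)2 (1.15 equiv), THF, −78 °C; 2-(phenylsulfonyl)-3-phenyloxaziridine (1.5 equiv), −78 °C, 15 min; AcOH quench at −78 °C
Reagents that add atoms: sodium bis(trimethylsilyl)amide, [Na+].C[Si](C)(C)[N-][Si](C)(C)C (sodium is in 22 only); 2-(phenylsulfonyl)-3-phenyloxaziridine, O=S(=O)(c1ccccc1)N1OC1c1ccccc1 (hydroxyl oxygen of 23)
Why: Evans asymmetric enolate hydroxylation, in which the chelated Z-enolate is oxidised by the Davis oxaziridine on the face opposite the benzyl group, so the (R)-auxiliary gives the (2R)-alcohol.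

Step 16
Reactants: 23 (4R)-4-benzyl-3-[(2R,4E,8E,12E)-15-(furan-3-yl)-2-hydroxy-4,8,12-trimethylpentadeca-4,8,12-trienoyl]-1,3-oxazolidin-2-one
Product: 24 methyl (2R,4E,8E,12E)-15-(furan-3-yl)-2-hydroxy-4,8,12-trimethylpentadeca-4,8,12-trienoate
Conditions: MeMgBr (1.3 equiv) added to MeOH/CH2Cl2 at 0 °C (gives MeOMgBr); then 23, 0 °C, 20 min; AcOH quench; auxiliary 19 recovered
Reagents that add atoms: methanol, CO (delivered as MeOMgBr)
Why: Magnesium-assisted transesterification cleaves the exocyclic imide carbonyl selectively, helped by chelation to the α-hydroxyl, under conditions too mild to epimerise C2.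

Step 17
Reactants: 24 methyl (2R,4E,8E,12E)-15-(furan-3-yl)-2-hydroxy-4,8,12-trimethylpentadeca-4,8,12-trienoate
Product: 25 methyl (2R,4E,8E,12E)-2-[(tert-butyldimethylsilyl)oxy]-15-(furan-3-yl)-4,8,12-trimethylpentadeca-4,8,12-trienoate
Conditions: TBSCl, imidazole, DMF, rt
Reagents that add atoms: tert-butyldimethylsilyl chloride, CC(C)(C)[Si](C)(C)Cl
Why: Silyl ether formation protects the α-hydroxyl from the strong base of the next step and inductively activates the ester toward acylation.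

Step 18
Reactants: 25 methyl (2R,4E,8E,12E)-2-[(tert-butyldimethylsilyl)oxy]-15-(furan-3-yl)-4,8,12-trimethylpentadeca-4,8,12-trienoate; 26 methyl propionate
Product: 29 methyl (4R,6E,10E,14E)-4-[(tert-butyldimethylsilyl)oxy]-17-(furan-3-yl)-2,6,10,14-tetramethyl-3-oxoheptadeca-6,10,14-trienoate (C2 epimers), via lithium enolate of methyl propionate 27 (not isolated), via lithium enolate of the keto ester 28 (not isolated)
Conditions: LiN(iPr)2 (3.0 equiv), 26 (3.1 equiv), THF, −78 °C, 30 min; then 25, −78 to −30 °C; AcOH quench at −78 °C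
Reagents that add atoms: lithium diisopropylamide, [Li+].CC(C)[N-]C(C)C (lithium is in 27 and 28 only)
Why: Crossed Claisen condensation joins the propionate and silyloxy-ester fragments by attack of the enolate on the α-oxygen-activated methyl ester, and immediate deprotonation of the β-keto ester to 28 drives the reaction and shields the C4 stereocentre from enolisation.

Step 19
Reactants: 29 methyl (4R,6E,10E,14E)-4-[(tert-butyldimethylsilyl)oxy]-17-(furan-3-yl)-2,6,10,14-tetramethyl-3-oxoheptadeca-6,10,14-trienoate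
Product: 32 (5R)-5-[(2E,6E,10E)-13-(furan-3-yl)-2,6,10-trimethyltrideca-2,6,10-trien-1-yl]-4-hydroxy-3-methylfuran-2(5H)-one, via gamma-hydroxy beta-keto ester 30 (not isolated), via tetrabutylammonium tetronate 31 (not isolated)
Conditions: Bu4NF (2.5 equiv), THF, 0 °C to rt; then cold 0.5 M HCl to pH 2–3, EtOAc extraction
Reagents that add atoms: tetrabutylammonium fluoride, CCCC[N+](CCCC)(CCCC)CCCC.[F-] (the cation is in 31 only)
Why: Fluoride desilylation frees the γ-oxygen, which lactonises onto the methyl ester (5-exo-trig acyl substitution) to the highly stabilised tetronate, with no bond to C5 broken so the (R) centre is retained.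

**Compound list**
1 | (2E,6E)-farnesol | CC(C)=CCC/C(C)=C/CC/C(C)=C/CO | starting material
2 | (2E,6E)-farnesyl acetate | CC(C)=CCC/C(C)=C/CC/C(C)=C/COC(C)=O | intermediate
3 | (2E,6E,10E)-12-hydroxy-3,7,11-trimethyldodeca-2,6,10-trien-1-yl acetate | OC/C(C)=C/CC/C(C)=C/CC/C(C)=C/COC(C)=O | intermediate
4 | (2E,6E,10E)-12-[(tert-butyldimethylsilyl)oxy]-3,7,11-trimethyldodeca-2,6,10-trien-1-yl acetate | CC(C)(C)[Si](C)(C)OC/C(C)=C/CC/C(C)=C/CC/C(C)=C/COC(C)=O | intermediate
5 | (2E,6E,10E)-12-[(tert-butyldimethylsilyl)oxy]-3,7,11-trimethyldodeca-2,6,10-trien-1-ol | CC(C)(C)[Si](C)(C)OC/C(C)=C/CC/C(C)=C/CC/C(C)=C/CO | intermediate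
6 | (2E,6E,10E)-12-[(tert-butyldimethylsilyl)oxy]-3,7,11-trimethyldodeca-2,6,10-trien-1-yl methanesulfonate | CC(C)(C)[Si](C)(C)OC/C(C)=C/CC/C(C)=C/CC/C(C)=C/COS(C)(=O)=O | intermediate
7 | tert-butyl{[(2E,6E,10E)-12-chloro-2,6,10-trimethyldodeca-2,6,10-trien-1-yl]oxy}dimethylsilane | CC(C)(C)[Si](C)(C)OC/C(C)=C/CC/C(C)=C/CC/C(C)=C/CCl | intermediate
8 | furan-3-ylmethanol | OCc1ccoc1 | starting material
9 | 3-(chloromethyl)furan | ClCc1ccoc1 | intermediate
10 | (furan-3-ylmethyl)magnesium chloride | Cl[Mg]Cc1ccoc1 | intermediate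
11 | tert-butyl{[(2E,6E,10E)-13-(furan-3-yl)-2,6,10-trimethyltrideca-2,6,10-trien-1-yl]oxy}dimethylsilane | CC(C)(C)[Si](C)(C)OC/C(C)=C/CC/C(C)=C/CC/C(C)=C/CCc1ccoc1 | intermediate
12 | (2E,6E,10E)-13-(furan-3-yl)-2,6,10-trimethyltrideca-2,6,10-trien-1-ol | OC/C(C)=C/CC/C(C)=C/CC/C(C)=C/CCc1ccoc1 | intermediate
13 | 3-[(3E,7E,11E)-13-bromo-4,8,12-trimethyltrideca-3,7,11-trien-1-yl]furan | BrC/C(C)=C/CC/C(C)=C/CC/C(C)=C/CCc1ccoc1 | intermediate
14 | diethyl malonate | CCOC(=O)CC(=O)OCC | starting material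
15 | sodium diethyl malonate | [Na+].CCOC(=O)[CH-]C(=O)OCC | intermediate
16 | diethyl 2-[(2E,6E,10E)-13-(furan-3-yl)-2,6,10-trimethyltrideca-2,6,10-trien-1-yl]malonate | CCOC(=O)C(C/C(C)=C/CC/C(C)=C/CC/C(C)=C/CCc1ccoc1)C(=O)OCC | intermediate
17 | 2-[(2E,6E,10E)-13-(furan-3-yl)-2,6,10-trimethyltrideca-2,6,10-trien-1-yl]malonic acid | OC(=O)C(C/C(C)=C/CC/C(C)=C/CC/C(C)=C/CCc1ccoc1)C(=O)O | intermediate
18 | (4E,8E,12E)-15-(furan-3-yl)-4,8,12-trimethylpentadeca-4,8,12-trienoic acid | OC(=O)CC/C(C)=C/CC/C(C)=C/CC/C(C)=C/CCc1ccoc1 | intermediate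
19 | (R)-4-benzyl-1,3-oxazolidin-2-one | O=C1OC[C@@H](Cc2ccccc2)N1 | starting material
20 | (4E,8E,12E)-15-(furan-3-yl)-4,8,12-trimethylpentadeca-4,8,12-trienoic pivalic anhydride | CC(C)(C)C(=O)OC(=O)CC/C(C)=C/CC/C(C)=C/CC/C(C)=C/CCc1ccoc1 | intermediate
21 | (4R)-4-benzyl-3-[(4E,8E,12E)-15-(furan-3-yl)-4,8,12-trimethylpentadeca-4,8,12-trienoyl]-1,3-oxazolidin-2-one | O=C1OC[C@@H](Cc2ccccc2)N1C(=O)CC/C(C)=C/CC/C(C)=C/CC/C(C)=C/CCc3ccoc3 | intermediate
22 | sodium (Z)-enolate of 21 | [Na+].O=C1OC[C@@H](Cc2ccccc2)N1/C([O-])=C/C/C(C)=C/CC/C(C)=C/CC/C(C)=C/CCc3ccoc3 | intermediate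
23 | (4R)-4-benzyl-3-[(2R,4E,8E,12E)-15-(furan-3-yl)-2-hydroxy-4,8,12-trimethylpentadeca-4,8,12-trienoyl]-1,3-oxazolidin-2-one | O=C1OC[C@@H](Cc2ccccc2)N1C(=O)[C@@H](C/C(C)=C/CC/C(C)=C/CC/C(C)=C/CCc3ccoc3)O | intermediate
24 | methyl (2R,4E,8E,12E)-15-(furan-3-yl)-2-hydroxy-4,8,12-trimethylpentadeca-4,8,12-trienoate | COC(=O)[C@@H](C/C(C)=C/CC/C(C)=C/CC/C(C)=C/CCc1ccoc1)O | intermediate
25 | methyl (2R,4E,8E,12E)-2-[(tert-butyldimethylsilyl)oxy]-15-(furan-3-yl)-4,8,12-trimethylpentadeca-4,8,12-trienoate | COC(=O)[C@@H](C/C(C)=C/CC/C(C)=C/CC/C(C)=C/CCc1ccoc1)O[Si](C)(C)C(C)(C)C | intermediate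
26 | methyl propionate | CCC(=O)OC | starting material
27 | lithium enolate of methyl propionate | [Li+].COC([O-])=CC | intermediate
28 | lithium enolate of keto ester 29 | [Li+].COC(=O)C(C)=C([O-])[C@@H](C/C(C)=C/CC/C(C)=C/CC/C(C)=C/CCc1ccoc1)O[Si](C)(C)C(C)(C)C | intermediate
29 | methyl (4R,6E,10E,14E)-4-[(tert-butyldimethylsilyl)oxy]-17-(furan-3-yl)-2,6,10,14-tetramethyl-3-oxoheptadeca-6,10,14-trienoate (C2 epimers) | COC(=O)C(C)C(=O)[C@@H](C/C(C)=C/CC/C(C)=C/CC/C(C)=C/CCc1ccoc1)O[Si](C)(C)C(C)(C)C | intermediate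
30 | methyl (4R,6E,10E,14E)-17-(furan-3-yl)-4-hydroxy-2,6,10,14-tetramethyl-3-oxoheptadeca-6,10,14-trienoate (C2 epimers) | COC(=O)C(C)C(=O)[C@@H](C/C(C)=C/CC/C(C)=C/CC/C(C)=C/CCc1ccoc1)O | intermediate
31 | tetrabutylammonium salt of the target (tetronate) | CCCC[N+](CCCC)(CCCC)CCCC.CC1=C([O-])[C@@H](C/C(C)=C/CC/C(C)=C/CC/C(C)=C/CCc2ccoc2)OC1=O | intermediate
32 | (5R)-5-[(2E,6E,10E)-13-(furan-3-yl)-2,6,10-trimethyltrideca-2,6,10-trien-1-yl]-4-hydroxy-3-methylfuran-2(5H)-one | CC1=C(O)[C@@H](C/C(C)=C/CC/C(C)=C/CC/C(C)=C/CCc2ccoc2)OC1=O | target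

**Summary**
Total step count: 19.
Longest linear sequence: 17 steps (1 to 32 through steps 1–5 and 8–19); the furan branch (steps 6–7) joins at step 8.

**Steps most likely to fail, with fallbacks**

Step 8 (Grignard coupling). The furan-3-ylmethyl Grignard reagent can dimerise, couple through the furan C2 position, or attack the allylic chloride in the gamma sense. The fallback reverses the polarity and sets out from 7. Displacement of the chloride with PhSO2Na in DMF gives the allylic sulfone tert-butyl{[(2E,6E,10E)-12-(benzenesulfonyl)-2,6,10-trimethyldodeca-2,6,10-trien-1-yl]oxy}dimethylsilane F1. Its lithio derivative (nBuLi, THF/DMPU, −78 °C) is alkylated with 3-(chloromethyl)furan 9 to give tert-butyl{[(2E,6E,10E)-12-(benzenesulfonyl)-13-(furan-3-yl)-2,6,10-trimethyltrideca-2,6,10-trien-1-yl]oxy}dimethylsilane F2 (racemic at the sulfonyl carbon). Reductive desulfonylation with LiBHEt3 and catalytic Pd(dppp)Cl2 in THF at 0 °C removes the sulfone without moving the alkene, and the route is rejoined at 11.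

Step 15 (enolate hydroxylation). Risks are incomplete conversion, addition of the enolate to the sulfonimine by-product, and imperfect diastereoselectivity. The fallback sets the stereocentre by C–C bond formation and sets out from bromide 13. The glycolate imide (S)-4-benzyl-3-{[(4-methoxybenzyl)oxy]acetyl}-1,3-oxazolidin-2-one F3 is made from (S)-4-benzyl-1,3-oxazolidin-2-one and [(4-methoxybenzyl)oxy]acetic acid through the pivalic mixed anhydride. Its sodium enolate (NaN(SiMe3)2, THF, −78 °C, used in excess) is alkylated with 13 at −78 to −45 °C, anti to the benzyl group, to give (S)-4-benzyl-3-{(2R,4E,8E,12E)-15-(furan-3-yl)-2-[(4-methoxybenzyl)oxy]-4,8,12-trimethylpentadeca-4,8,12-trienoyl}-1,3-oxazolidin-2-one F4. Methanolysis with MeOMgBr gives methyl (2R,4E,8E,12E)-15-(furan-3-yl)-2-[(4-methoxybenzyl)oxy]-4,8,12-trimethylpentadeca-4,8,12-trienoate F5. Brief buffered DDQ treatment (CH2Cl2/pH 7 buffer, 0 °C) removes the 4-methoxybenzyl group, and the route is rejoined at 24. Furan tolerance to DDQ is the weak point of this fallback.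

Step 18 (crossed Claisen condensation). Acylation of the hindered α-silyloxy ester may be slow relative to self-condensation of the propionate enolate, and partial enolisation of 25 would erode the stereocentre. The fallback replaces the Claisen by an intermolecular aldol addition followed by oxidation and sets out from 25. Reduction with iBu2AlH (CH2Cl2, −78 °C) gives (2R,4E,8E,12E)-2-[(tert-butyldimethylsilyl)oxy]-15-(furan-3-yl)-4,8,12-trimethylpentadeca-4,8,12-trienal F6. This is added at −78 °C to the lithium enolate 27 to give methyl (4R,6E,10E,14E)-4-[(tert-butyldimethylsilyl)oxy]-17-(furan-3-yl)-3-hydroxy-2,6,10,14-tetramethylheptadeca-6,10,14-trienoate F7 (diastereomer mixture at C2 and C3, which does not matter). Dess–Martin periodinane (NaHCO3, CH2Cl2, rt) oxidises the carbinol, and the route is rejoined at 29.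

**Further compounds**
F1 | step 8 | tert-butyl{[(2E,6E,10E)-12-(benzenesulfonyl)-2,6,10-trimethyldodeca-2,6,10-trien-1-yl]oxy}dimethylsilane | CC(C)(C)[Si](C)(C)OC/C(C)=C/CC/C(C)=C/CC/C(C)=C/CS(=O)(=O)c1ccccc1
F2 | step 8 | tert-butyl{[(2E,6E,10E)-12-(benzenesulfonyl)-13-(furan-3-yl)-2,6,10-trimethyltrideca-2,6,10-trien-1-yl]oxy}dimethylsilane | CC(C)(C)[Si](C)(C)OC/C(C)=C/CC/C(C)=C/CC/C(C)=C/C(Cc1ccoc1)S(=O)(=O)c2ccccc2
F3 | step 15 | (S)-4-benzyl-3-{[(4-methoxybenzyl)oxy]acetyl}-1,3-oxazolidin-2-one | O=C1OC[C@H](Cc2ccccc2)N1C(=O)COCc3ccc(OC)cc3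
F4 | step 15 | (S)-4-benzyl-3-{(2R,4E,8E,12E)-15-(furan-3-yl)-2-[(4-methoxybenzyl)oxy]-4,8,12-trimethylpentadeca-4,8,12-trienoyl}-1,3-oxazolidin-2-one | O=C1OC[C@H](Cc2ccccc2)N1C(=O)[C@@H](C/C(C)=C/CC/C(C)=C/CC/C(C)=C/CCc3ccoc3)OCc4ccc(OC)cc4
F5 | step 15 | methyl (2R,4E,8E,12E)-15-(furan-3-yl)-2-[(4-methoxybenzyl)oxy]-4,8,12-trimethylpentadeca-4,8,12-trienoate | COC(=O)[C@@H](C/C(C)=C/CC/C(C)=C/CC/C(C)=C/CCc1ccoc1)OCc2ccc(OC)cc2
F6 | step 18 | (2R,4E,8E,12E)-2-[(tert-butyldimethylsilyl)oxy]-15-(furan-3-yl)-4,8,12-trimethylpentadeca-4,8,12-trienal | O=C[C@@H](C/C(C)=C/CC/C(C)=C/CC/C(C)=C/CCc1ccoc1)O[Si](C)(C)C(C)(C)C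
F7 | step 18 | methyl (4R,6E,10E,14E)-4-[(tert-butyldimethylsilyl)oxy]-17-(furan-3-yl)-3-hydroxy-2,6,10,14-tetramethylheptadeca-6,10,14-trienoate | COC(=O)C(C)C(O)[C@@H](C/C(C)=C/CC/C(C)=C/CC/C(C)=C/CCc1ccoc1)O[Si](C)(C)C(C)(C)C
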